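## Structural features

The target is a depside: two benzene rings joined by an aryl ester, with the carbonyl carbon on C1 of ring A and the ester oxygen on C4 of ring B. Ring A is numbered here with C1 carrying the carbonyl, C2 the free hydroxyl, C4 a methoxy group and C6 the heptyl chain. Ring B carries the carboxylic acid at C1, a methoxy group at C2, the depside oxygen at C4 and the pentyl chain at C6, so each carbonyl is flanked by an oxygen and an alkyl chain. There are no stereocentres and no rings beyond the two arenes, so the problem is regiochemistry and oxygen differentiation. Four aryl oxygens must end in four different states: one free hydroxyl, one acylated oxygen, and two methyl ethers in complementary positions (para to the carbonyl on ring A, ortho on ring B). The fragile parts are the depside ester, which is labile to base and nucleophiles and cannot survive a late Lewis-acidic ether cleavage selectively, and the electron-rich ortho-oxygenated benzoic acids, which decarboxylate in hot acid. The real difficulty is to build the contiguous heptyl/carboxyl/oxygen triad of ring A with full regiocontrol and to esterify a doubly ortho-substituted benzoic acid. The key step exploits the adjacency of C6 (heptyl), C1 (carboxyl) and C2 (oxygen) in ring A, which is the pattern left when a carbon nucleophile and a carbon electrophile add across a 3-alkoxybenzyne.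

## Logic of the disconnections

19 to 18: the O–CH2Ph bond on the ring A C2 oxygen is cut. That hydroxyl must be masked while the depside bond is made, ring B is methylated and the aldehyde is oxidised. Hydrogenolysis is neutral and spares the depside ester; the demand is that nothing else in 18 is reducible.

18 to 17: the ring B carboxyl is traced back to a formyl group. An aldehyde can be placed regioselectively on the resorcinol in one step and needs no ester protecting group. The forward oxidation must spare two alkoxy-substituted rings, a benzyl ether and the aryl ester.

17 to 16: the O–CH3 bond at ring B C2 is cut. With the C4 oxygen of ring B already acylated, the C2 hydroxyl is the only free phenol, so the depside acyl group itself serves as the protecting group and no separate protection of ring B is needed. The forward alkylation must use a base mild enough to leave the aryl ester intact, which is why ring A carries no free hydroxyl at this stage.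

16 to 11 and 14: the depside acyl C–O bond is cut, giving two fragments of similar size. The forward step must acylate the non-chelated C4 hydroxyl of 14 with a di-ortho-substituted acid, which calls for acylium-type activation through 15.

14 to 12: the ring B C1–CHO bond is cut. Compound 12 is symmetrical and commercial; the forward formylation must go para to one hydroxyl and ortho to the other, not between the two hydroxyls.

11 to 10 to 9: the two benzyl groups are removed in thought (ester hydrolysis, then both O–benzyl bonds). The detour through 10 is the price of a clean mono-O-benzyl acid.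

9 to 8: the ring A C2 oxygen is traced back to a methyl ether. The two methoxy groups of 8 differ only in that one can chelate to the carboxyl group, and the forward cleavage must use exactly that difference.

8 to 3, 2 and 4 (through 5, 6 and 7): the C6–heptyl and C1–carboxyl bonds of ring A are cut together. This reduces a tetrasubstituted arene to a symmetrical commercial chloroarene, a Grignard reagent and a one-carbon electrophile. The forward step needs regioselective metalation, elimination to 6, addition of 2 at the carbon remote from the flanking methoxy group, and capture of 7 by 4.

2 to 1: the C–Mg bond is cut; 1 is commercial.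

## Other disconnections considered

Alternative 1: Ring A would be cut at C1–C2 and C5–C6 and built by cycloaddition of diene A1 to the aryl alkynoate A3, itself the ester of ring B phenol A2 with the C10 alkynoic acid. The adduct would aromatise on acidic work-up to A4, and one hydrogenolysis would then give 19.
- In its favour: the diene delivers ring A with the C2 hydroxyl free and the C4 oxygen already methylated, so no demethylation and no ring A protection are needed. On this point it is better than the chosen plan.
- Also better: the depside bond is made as an unhindered alkynoate ester, not by transfer of a di-ortho-substituted aroyl group.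
- Against it: a β-alkyl alkynoate is a sluggish dienophile, and the heat required would expose a moisture-sensitive ketene acetal and an activated aryl ester to decomposition and conjugate addition.
- Against it: aromatisation must expel the alkoxy group and not the silyloxy group from the acetal carbon; otherwise the ring A C2 oxygen ends as a methyl ether.
- Against it: A2 needs roughly five steps from 12 (carboxyl installation, benzyl ester, protection, methylation, deprotection).
- Comparison: regiocontrol should be equal, since polarity matching in the cycloaddition is as clear as methoxy direction in the aryne addition. The step count is about equal once A1 and A2 are included. The chosen plan is preferred because its key step is a more robust polar process on simple, stable partners.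

Alternative 2: Ring B would be cut at C1–C6 and C2–C3 and assembled from malonate A5 and enone A6 by conjugate addition and ring closure to A7. The closure is, strictly, a Claisen-type acylation of a ketone enolate by an ester, not a Dieckmann condensation. Dehydrogenation would then give the resorcylate A8.
- In its favour: the carboxyl carbon of ring B is placed unambiguously and already as a benzyl ester. A8 could be used exactly as 14 is (acylation at the C4 hydroxyl, late O-methylation), and the final hydrogenolysis would free the acid. That removes the aldehyde oxidation, and on this point it is better than the chosen plan.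
- Against it: it reaches ring B in two steps (three if A6 must be made) where formylation of 12 takes one. The aromatisation needs an oxidant that can also halogenate the electron-rich ring. Two stereocentres are made only to be destroyed.
- Against it: it leaves ring A and the depside bond unsolved, so it could replace steps 6 and 9 but not the aryne step.
- Comparison: step economy is equal if A6 is bought and one step worse if not.

Alternative 3: The depside C–O bond and the ring A C1–C6 bond would be formed from dioxinone A9 and phenol A2. Thermolysis of A9 would give an acylketene that A2 captures to form the aryl triketo ester A10, and base-mediated aldol closure followed by acid-mediated dehydration would give A11.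
- In its favour: the hindered ester is formed before ring A exists, so the difficult aroyl transfer never arises. On this point it is better than the chosen plan. The sequence is convergent and mirrors polyketide folding.
- Against it: A11 has both ring A hydroxyls free, so a selective methylation of the non-chelated C4 hydroxyl is still needed, on a depside whose ring A can now fragment through a ketene-forming elimination under base.
- Against it: A10 can also close through oxygen to a pyranone with loss of the ring B phenoxide.
- Against it: A9 is a labile compound needing several steps, and A2 needs about five.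
- Comparison: the stereochemical demand is equal (none), but the route is longer overall. The chosen plan starts with both ring A oxygens methylated and tells them apart by chelation, which is the more secure differentiation.

Key step: step 2

Remarks on the chemistry:
- Aryne 6 is not itself symmetrical. The symmetrical species is chloroarene 3, so only one aryne can form and the only regiochemical question is the direction of addition.
- Ring B is carried as an aldehyde, with the depside acyl group doubling as the protecting group for its C4 oxygen. A preformed 4-hydroxy-2-methoxy benzyl ester of ring B would cost about four more steps from 12.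
- Magnesium, benzyl bromide, iodomethane and the other reagents are taken as commercial.

## Route

Step 1
Reactants: 1 1-bromoheptane
Product: 2 heptylmagnesium bromide
Conditions: Mg turnings, cat. I2, THF, 40 °C then rt
Reagents that add atoms: magnesium, [Mg]
Why: Grignard formation by insertion of magnesium into the primary C–Br bond; slow addition of 1 limits Wurtz coupling, and the solution is titrated and used directly.

Step 2
Reactants: 3 1-chloro-3,5-dimethoxybenzene; 2 heptylmagnesium bromide; 4 carbon dioxide
Product: 8 2-heptyl-4,6-dimethoxybenzoic acid, via (2-chloro-4,6-dimethoxyphenyl)lithium 5 (not isolated), via 3,5-dimethoxybenzyne 6 (not isolated), via (2-heptyl-4,6-dimethoxyphenyl)magnesium bromide 7 (not isolated)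
Conditions: lithium 2,2,6,6-tetramethylpiperidide (LiTMP, 1.1 equiv, from the amine and n-BuLi), THF, −78 °C; 2 (2.5 equiv), −78 °C → rt; CO2 (4), −20 °C → rt; aq HCl
Reagents that add atoms: none
Why: LiTMP removes the proton of 3 flanked by chlorine and methoxy, the most acidic site; a lithio species between the two methoxy groups has no leaving group beside it and should be returned by the liberated amine, and on warming aryllithium 5 loses LiCl to give aryne 6. Grignard reagent 2 adds to the strained triple bond at the carbon remote from the neighbouring methoxy group, because that carbon has the wider internal angle and the developing carbanion is best stabilised inductively next to oxygen, so 7 carries magnesium exactly between heptyl and methoxy. Carbon dioxide then carboxylates 7 at that carbon, so the heptyl–C6 and carboxyl–C1 bonds of ring A are made in one flask. The closest known reaction type is carbomagnesiation of an aryne released from an ortho-metalated haloarene, followed by electrophilic quench of the new aryl Grignard, as practised in one-pot biaryl and resorcylate syntheses. No ring is closed and no stereocentre is formed. The only selectivity needed is regiochemical: 3 is symmetrical, so a single aryne can arise, and the methoxy group beside the triple bond directs the addition. An excess of 2 and slow warming should keep the hindered amide and aryl anions from competing for the aryne.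

Step 3
Reactants: 8 2-heptyl-4,6-dimethoxybenzoic acid
Product: 9 2-heptyl-6-hydroxy-4-methoxybenzoic acid
Conditions: BCl3 (2.5 equiv), CH2Cl2, −78 → 0 °C; H2O
Reagents that add atoms: none
Why: Chelation-controlled ether cleavage: BCl3 bridges the carboxyl group and the ortho methoxy oxygen in a six-membered chelate and chloride removes that methyl group, while the para methoxy group cannot chelate and should survive at low temperature.

Step 4
Reactants: 9 2-heptyl-6-hydroxy-4-methoxybenzoic acid
Product: 10 benzyl 2-(benzyloxy)-6-heptyl-4-methoxybenzoate
Conditions: BnBr (2.5 equiv), K2CO3, DMF, 60 °C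
Reagents that add atoms: benzyl bromide, BrCc1ccccc1
Why: Double Williamson-type O-alkylation; carbonate in DMF alkylates the carboxylate and, on warming, the hydrogen-bonded phenoxide.

Step 5
Reactants: 10 benzyl 2-(benzyloxy)-6-heptyl-4-methoxybenzoate
Product: 11 2-(benzyloxy)-6-heptyl-4-methoxybenzoic acid
Conditions: KOH, DMSO/H2O, 90 °C; aq HCl
Reagents that add atoms: potassium hydroxide, [K+].[OH-]
Why: Saponification of the hindered benzyl ester in aqueous DMSO; attack of hydroxide at the acyl carbon or at the benzylic carbon leads to the same carboxylate, and the aryl benzyl ether is stable to base.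

Step 6
Reactants: 12 olivetol (5-pentylbenzene-1,3-diol)
Product: 14 2,4-dihydroxy-6-pentylbenzaldehyde, via the aryl dimethyliminium chloride 13 (not isolated)
Conditions: POCl3, DMF, 0 °C → rt; H2O, 50 °C
Reagents that add atoms: N,N-dimethylformamide, CN(C)C=O; water, O
Why: Vilsmeier–Haack formylation; the chloroiminium ion attacks the resorcinol para to one hydroxyl and ortho to the other, the usual site for 5-alkylresorcinols, and water hydrolyses iminium salt 13 to the aldehyde.

Step 7
Reactants: 11 2-(benzyloxy)-6-heptyl-4-methoxybenzoic acid; 14 2,4-dihydroxy-6-pentylbenzaldehyde
Product: 16 4-formyl-3-hydroxy-5-pentylphenyl 2-(benzyloxy)-6-heptyl-4-methoxybenzoate, via the mixed trifluoroacetic anhydride 15 (not isolated)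
Conditions: (CF3CO)2O, toluene, 0 °C → rt; aq NaHCO3
Reagents that add atoms: none
Why: Classical depside esterification through a mixed trifluoroacetic anhydride and the derived acylium ion, which is unhindered at carbon although the acid is di-ortho-substituted; of the two hydroxyls of 14 only the one para to the formyl group is free of the hydrogen bond to the carbonyl, so O-acylation should occur there.

Step 8
Reactants: 16 4-formyl-3-hydroxy-5-pentylphenyl 2-(benzyloxy)-6-heptyl-4-methoxybenzoate
Product: 17 4-formyl-3-methoxy-5-pentylphenyl 2-(benzyloxy)-6-heptyl-4-methoxybenzoate
Conditions: MeI, K2CO3, acetone, 50 °C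
Reagents that add atoms: iodomethane, CI
Why: Williamson O-methylation of the only free phenol, the depside acyl group serving as protecting group for the other ring B oxygen; the hindered aroyl carbonyl and the absence of a free ring A hydroxyl (no ketene-forming elimination) should let the aryl ester survive carbonate in acetone.

Step 9
Reactants: 17 4-formyl-3-methoxy-5-pentylphenyl 2-(benzyloxy)-6-heptyl-4-methoxybenzoate
Product: 18 4-{[2-(benzyloxy)-6-heptyl-4-methoxybenzoyl]oxy}-2-methoxy-6-pentylbenzoic acid
Conditions: NaClO2, NaH2PO4, 2-methyl-2-butene, t-BuOH/THF/H2O, rt
Reagents that add atoms: sodium chlorite, [Na+].[O-]Cl=O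
Why: Pinnick oxidation of the aryl aldehyde; 2-methyl-2-butene scavenges hypochlorous acid so the alkoxy-substituted rings are not chlorinated, and the benzyl ether and aryl ester are inert in the buffered medium.

Step 10
Reactants: 18 4-{[2-(benzyloxy)-6-heptyl-4-methoxybenzoyl]oxy}-2-methoxy-6-pentylbenzoic acid
Product: 19 4-[(2-heptyl-6-hydroxy-4-methoxybenzoyl)oxy]-2-methoxy-6-pentylbenzoic acid (target)
Conditions: H2 (1 atm), 10% Pd/C, EtOAc, rt
Reagents that add atoms: none
Why: Hydrogenolysis of the aryl benzyl ether over palladium on carbon under neutral conditions; the depside ester, the methyl ethers and the free acid are untouched, and no stereocentre is involved.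

## Compound list

1 | 1-bromoheptane | CCCCCCCBr | starting material
2 | heptylmagnesium bromide | CCCCCCC[Mg]Br | intermediate
3 | 1-chloro-3,5-dimethoxybenzene | COc1cc(Cl)cc(OC)c1 | starting material
4 | carbon dioxide | O=C=O | starting material
5 | (2-chloro-4,6-dimethoxyphenyl)lithium | [Li]c1c(Cl)cc(OC)cc1OC | intermediate (not isolated)
6 | 3,5-dimethoxybenzyne (1,2-didehydro-3,5-dimethoxybenzene) | COC1=CC(OC)=CC#C1 | intermediate (not isolated)
7 | (2-heptyl-4,6-dimethoxyphenyl)magnesium bromide | CCCCCCCc1cc(OC)cc(OC)c1[Mg]Br | intermediate (not isolated)
8 | 2-heptyl-4,6-dimethoxybenzoic acid | CCCCCCCc1cc(OC)cc(OC)c1C(=O)O | intermediate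
9 | 2-heptyl-6-hydroxy-4-methoxybenzoic acid | CCCCCCCc1cc(OC)cc(O)c1C(=O)O | intermediate
10 | benzyl 2-(benzyloxy)-6-heptyl-4-methoxybenzoate | CCCCCCCc1cc(OC)cc(OCc2ccccc2)c1C(=O)OCc1ccccc1 | intermediate
11 | 2-(benzyloxy)-6-heptyl-4-methoxybenzoic acid | CCCCCCCc1cc(OC)cc(OCc2ccccc2)c1C(=O)O | intermediate
12 | olivetol (5-pentylbenzene-1,3-diol) | CCCCCc1cc(O)cc(O)c1 | starting material
13 | [(2,4-dihydroxy-6-pentylphenyl)methylidene]dimethylammonium chloride | CCCCCc1cc(O)cc(O)c1C=[N+](C)C.[Cl-] | intermediate (not isolated)
14 | 2,4-dihydroxy-6-pentylbenzaldehyde | CCCCCc1cc(O)cc(O)c1C=O | intermediate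
15 | 2-(benzyloxy)-6-heptyl-4-methoxybenzoic trifluoroacetic anhydride | CCCCCCCc1cc(OC)cc(OCc2ccccc2)c1C(=O)OC(=O)C(F)(F)F | intermediate (not isolated)
16 | 4-formyl-3-hydroxy-5-pentylphenyl 2-(benzyloxy)-6-heptyl-4-methoxybenzoate | CCCCCCCc1cc(OC)cc(OCc2ccccc2)c1C(=O)Oc1cc(CCCCC)c(C=O)c(O)c1 | intermediate
17 | 4-formyl-3-methoxy-5-pentylphenyl 2-(benzyloxy)-6-heptyl-4-methoxybenzoate | CCCCCCCc1cc(OC)cc(OCc2ccccc2)c1C(=O)Oc1cc(CCCCC)c(C=O)c(OC)c1 | intermediate
18 | 4-{[2-(benzyloxy)-6-heptyl-4-methoxybenzoyl]oxy}-2-methoxy-6-pentylbenzoic acid | CCCCCCCc1cc(OC)cc(OCc2ccccc2)c1C(=O)Oc1cc(CCCCC)c(C(=O)O)c(OC)c1 | intermediate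
19 | 4-[(2-heptyl-6-hydroxy-4-methoxybenzoyl)oxy]-2-methoxy-6-pentylbenzoic acid | CCCCCCCc1cc(OC)cc(O)c1C(=O)Oc1cc(CCCCC)c(C(=O)O)c(OC)c1 | target

## Step count and least certain steps

Total: 10 steps. Longest linear sequence: 9 steps (1, 2, 3, 4, 5, 7, 8, 9, 10); the ring B branch contributes step 6.

Step 2 (key step). The metalation may not funnel fully to the position between chlorine and methoxy, so a species metalated between the two methoxy groups could persist and be carboxylated. The aryne may also be intercepted by the amide or by aryl anions instead of by the alkyl Grignard reagent, and carboxylation of surplus 2 gives a second acid that complicates purification. Fallback: a route that avoids the aryne, setting out from 3 and 2 and returning at 8. Kumada–Corriu coupling of 3 with 2 under NiCl2(dppp) catalysis in THF should give 1-heptyl-3,5-dimethoxybenzene F1. Vilsmeier–Haack formylation (POCl3, DMF) para to one methoxy group and next to the chain should give 2-heptyl-4,6-dimethoxybenzaldehyde F2. Chlorite oxidation under the conditions of step 9 would then give 8.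

Step 3. The free acid may bind BCl3 as a poorly soluble acyloxyborane, so cleavage may stall. Forcing it could cleave the para methyl ether as well or cause protodecarboxylation of the electron-rich salicylic acid during work-up. Fallback: ester-directed demethylation, setting out from 8 and returning at 11. Esterification of 8 (MeI, K2CO3, DMF) should give methyl 2-heptyl-4,6-dimethoxybenzoate F3. BCl3 in CH2Cl2 at low temperature should cleave only the chelated ether, giving methyl 2-heptyl-6-hydroxy-4-methoxybenzoate F4. Benzylation (BnBr, K2CO3, DMF) should give methyl 2-(benzyloxy)-6-heptyl-4-methoxybenzoate F5, and hydrolysis (KOH, DMSO/H2O, 90 °C) would give 11, bypassing 9 and 10.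

Step 7. The acylium ion may acylate carbon of the electron-rich ring B instead of oxygen, the phenol may be consumed as its trifluoroacetate, or the acidic medium may cleave the benzyl ether. Fallback: base-mediated acylation of the phenoxide with an isolated acyl chloride, setting out from 11 and returning at 16. Treatment of 11 with oxalyl chloride and catalytic DMF in CH2Cl2 should give 2-(benzyloxy)-6-heptyl-4-methoxybenzoyl chloride F6. This would be added to 14 with Et3N and catalytic 4-(dimethylamino)pyridine in CH2Cl2 at 0 °C, where the more acidic, non-chelated hydroxyl is acylated to give 16.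

Step 8. Carbonate may cleave or transfer the activated aryl ester before the hydrogen-bonded hydroxyl is fully alkylated. Fallback: methylate ring B before the depside bond exists, setting out from 14 and returning at 17. Selective silylation of the non-chelated hydroxyl (triisopropylsilyl chloride, imidazole, DMF) should give 2-hydroxy-6-pentyl-4-[(triisopropylsilyl)oxy]benzaldehyde F7. Methylation (MeI, K2CO3, acetone) should give 2-methoxy-6-pentyl-4-[(triisopropylsilyl)oxy]benzaldehyde F8, and desilylation (Bu4NF, THF) should give 4-hydroxy-2-methoxy-6-pentylbenzaldehyde F9. Acylation of F9 with 11 under the conditions of step 7 would give 17, bypassing 16.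

## Further compounds

F1 | step 2 | 1-heptyl-3,5-dimethoxybenzene | CCCCCCCc1cc(OC)cc(OC)c1
F2 | step 2 | 2-heptyl-4,6-dimethoxybenzaldehyde | CCCCCCCc1cc(OC)cc(OC)c1C=O
F3 | step 3 | methyl 2-heptyl-4,6-dimethoxybenzoate | CCCCCCCc1cc(OC)cc(OC)c1C(=O)OC
F4 | step 3 | methyl 2-heptyl-6-hydroxy-4-methoxybenzoate | CCCCCCCc1cc(OC)cc(O)c1C(=O)OC
F5 | step 3 | methyl 2-(benzyloxy)-6-heptyl-4-methoxybenzoate | CCCCCCCc1cc(OC)cc(OCc2ccccc2)c1C(=O)OC
F6 | step 7 | 2-(benzyloxy)-6-heptyl-4-methoxybenzoyl chloride | CCCCCCCc1cc(OC)cc(OCc2ccccc2)c1C(Cl)=O
F7 | step 8 | 2-hydroxy-6-pentyl-4-[(triisopropylsilyl)oxy]benzaldehyde | CCCCCc1cc(O[Si](C(C)C)(C(C)C)C(C)C)cc(O)c1C=O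
F8 | step 8 | 2-methoxy-6-pentyl-4-[(triisopropylsilyl)oxy]benzaldehyde | CCCCCc1cc(O[Si](C(C)C)(C(C)C)C(C)C)cc(OC)c1C=O
F9 | step 8 | 4-hydroxy-2-methoxy-6-pentylbenzaldehyde | CCCCCc1cc(O)cc(OC)c1C=O
A1 | alternative 1 | (1E)-1,3-dimethoxy-1-(trimethylsilyloxy)buta-1,3-diene | C=C(OC)/C=C(/O[Si](C)(C)C)OC
A2 | alternative 1 | benzyl 4-hydroxy-2-methoxy-6-pentylbenzoate | CCCCCc1cc(O)cc(OC)c1C(=O)OCc1ccccc1
A3 | alternative 1 | benzyl 4-(dec-2-ynoyloxy)-2-methoxy-6-pentylbenzoate | CCCCCCCC#CC(=O)Oc1cc(CCCCC)c(C(=O)OCc2ccccc2)c(OC)c1
A4 | alternative 1 | benzyl 4-[(2-heptyl-6-hydroxy-4-methoxybenzoyl)oxy]-2-methoxy-6-pentylbenzoate | CCCCCCCc1cc(OC)cc(O)c1C(=O)Oc1cc(CCCCC)c(C(=O)OCc2ccccc2)c(OC)c1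
A5 | alternative 2 | dibenzyl malonate | O=C(CC(=O)OCc1ccccc1)OCc1ccccc1
A6 | alternative 2 | (E)-non-3-en-2-one | CCCCC/C=C/C(C)=O
A7 | alternative 2 | benzyl trans-2,4-dioxo-6-pentylcyclohexane-1-carboxylate (racemic) | CCCCC[C@@H]1CC(=O)CC(=O)[C@H]1C(=O)OCc1ccccc1
A8 | alternative 2 | benzyl 2,4-dihydroxy-6-pentylbenzoate | CCCCCc1cc(O)cc(O)c1C(=O)OCc1ccccc1
A9 | alternative 3 | 6-(2,4-dioxoundecyl)-2,2-dimethyl-4H-1,3-dioxin-4-one | CCCCCCCC(=O)CC(=O)CC1=CC(=O)OC(C)(C)O1
A10 | alternative 3 | benzyl 2-methoxy-6-pentyl-4-[(3,5,7-trioxotetradecanoyl)oxy]benzoate | CCCCCCCC(=O)CC(=O)CC(=O)CC(=O)Oc1cc(CCCCC)c(C(=O)OCc2ccccc2)c(OC)c1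
A11 | alternative 3 | benzyl 4-[(2-heptyl-4,6-dihydroxybenzoyl)oxy]-2-methoxy-6-pentylbenzoate | CCCCCCCc1cc(O)cc(O)c1C(=O)Oc1cc(CCCCC)c(C(=O)OCc2ccccc2)c(OC)c1
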